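**Plan**
- Flavanone numbering is used, piperidine atoms primed; the target is (2S,2'R). After removal of three O-benzyl groups, ring C is cut at C4–C4a (Friedel–Crafts acylation) and O1–C2 (Mitsunobu etherification). Ring A is then cut at C6–C7 and C4a–C5 (the labels C5/C7 and C4a/C8 are interchangeable until ring C exists).
- Enabling feature: ring A is a phloroglucinol in which C6 carries the piperidine between the oxygenated C5 and C7, and the third oxygen (on C8a) is para to C6. A 3-alkoxycyclobutenone and a siloxyalkyne give exactly this array with the three oxygens as OH, OSi and O-allyl, so no 6- versus 8-substitution problem arises.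
- Forward order: the piperidine ring is bought, ring A is built by benzannulation (step 5), ring B arrives with the C2–C3–C4 chain (step 10), and ring C closes last (step 13).
- Stereochemistry: C2' comes from the chiral pool and is carried through unchanged. C2 is set as an R carbinol by Brown allylboration and inverted to S in the Mitsunobu etherification.
- The N-methyl carbon is the former Boc carbonyl (LiAlH4 reduction), and the last step is a single hydrogenolysis.

Key step: step 5

Assumption: compound 1 is bought enantiopure (otherwise it is one borane reduction away from (R)-N-Boc-pipecolic acid).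

**Step 1**
Reactants: 1 tert-butyl (R)-2-(hydroxymethyl)piperidine-1-carboxylate
Product: 2 tert-butyl (R)-2-formylpiperidine-1-carboxylate
Conditions: Dess–Martin periodinane (1.2 equiv), CH2Cl2, 0 °C → rt; used crude
Reagents that add atoms: none
Why: Dess–Martin oxidation of the primary alcohol stops at the aldehyde under neutral conditions, so the α-amino stereocentre should not epimerize if 2 is used at once.

**Step 2**
Reactants: 2 tert-butyl (R)-2-formylpiperidine-1-carboxylate
Product: 3 tert-butyl (R)-2-ethynylpiperidine-1-carboxylate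
Conditions: dimethyl (1-diazo-2-oxopropyl)phosphonate (1.3 equiv), K2CO3 (2 equiv), MeOH, 0 °C → rt
Reagents that add atoms: dimethyl (1-diazo-2-oxopropyl)phosphonate, COP(=O)(OC)C(=[N+]=[N-])C(C)=O
Why: Seyferth–Gilbert homologation in its Ohira–Bestmann form, in which the diazomethylphosphonate anion adds to the aldehyde, loses dimethyl phosphate and N2 and rearranges to the alkyne, while the mild carbonate base at 0 °C should leave C2' intact.

**Step 3**
Reactants: 3 tert-butyl (R)-2-ethynylpiperidine-1-carboxylate
Product: 6 tert-butyl (R)-2-[(triisopropylsilyloxy)ethynyl]piperidine-1-carboxylate, via lithium acetylide 4 (not isolated), via lithium ynolate 5 (not isolated)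
Conditions: LiN(SiMe3)2 (2.1 equiv), t-BuOOH (1.0 equiv), THF, −78 → 0 °C; then i-Pr3SiOTf (1.2 equiv), −78 → 0 °C
Reagents that add atoms: tert-butyl hydroperoxide, CC(C)(C)OO; triisopropylsilyl trifluoromethanesulfonate, CC(C)[Si](OS(=O)(=O)C(F)(F)F)(C(C)C)C(C)C
Why: Electrophilic oxygen transfer from lithium tert-butyl peroxide to acetylide 4 gives ynolate 5, which the bulky silyl triflate silylates on oxygen to the siloxyalkyne; the amide base is too weak to remove the propargylic C2'–H.

**Step 4**
Reactants: 7 3-ethoxycyclobut-2-en-1-one; 8 prop-2-en-1-ol (allyl alcohol)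
Product: 9 3-(prop-2-en-1-yloxy)cyclobut-2-en-1-one
Conditions: pyridinium p-toluenesulfonate (5 mol %), excess 8 as solvent, 40 °C, EtOH removed under reduced pressure, dry conditions
Reagents that add atoms: none
Why: Acid-catalysed alkoxy exchange of a vinylogous ester (conjugate addition of allyl alcohol to the protonated enone, then loss of ethanol), driven by excess allyl alcohol and removal of ethanol.

**Step 5**
Reactants: 6 tert-butyl (R)-2-[(triisopropylsilyloxy)ethynyl]piperidine-1-carboxylate; 9 3-(prop-2-en-1-yloxy)cyclobut-2-en-1-one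
Product: 14 tert-butyl (R)-2-[2-hydroxy-4-(prop-2-en-1-yloxy)-6-(triisopropylsilyloxy)phenyl]piperidine-1-carboxylate, via vinylketene 10 (not isolated), via alkenylcyclobutenone 11 (not isolated), via dienylketene 12 (not isolated), via cyclohexadienone 13 (not isolated)
Conditions: toluene (0.5 M), 6 (1.2 equiv), 80 °C, then 105 °C
Reagents that add atoms: none
Why: On heating, 9 opens by four-electron electrocyclic ring opening to vinylketene 10, whose ketene C=C adds across the siloxyalkyne in a [2+2] cycloaddition to give 11; a second four-electron opening gives dienylketene 12, and ring A closes by thermal six-electron electrocyclization to dienone 13, which tautomerizes to phenol 14, so that C6–C7 and C4a–C5 are the two new skeletal bonds. The closest known reaction type is the thermal benzannulation of cyclobutenones with trialkylsiloxyalkynes to resorcinol monosilyl ethers (Danheiser benzannulation); the 3-alkoxy group on the cyclobutenone and the carbamate-bearing stereocentre on the alkyne are substituent variations within that class. No stereocentre is created, because the sp3 ring carbon of 11 is lost on aromatization. The selectivity needed is regiochemical: the electrophilic ketene carbonyl carbon must bond to the nucleophilic alkyne carbon remote from oxygen, the one bearing the piperidine, which the polarization of the ynol silyl ether secures and which places C2' between the OH and OSi groups with the allyloxy group para to it. C2' must keep its configuration, which the neutral, base-free thermal conditions and the non-acidic propargylic C–H should ensure. A slight excess of the alkyne limits O-acylation of 14 by 10.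

**Step 6**
Reactants: 14 tert-butyl (R)-2-[2-hydroxy-4-(prop-2-en-1-yloxy)-6-(triisopropylsilyloxy)phenyl]piperidine-1-carboxylate
Product: 16 tert-butyl (R)-2-[2,6-bis(benzyloxy)-4-(prop-2-en-1-yloxy)phenyl]piperidine-1-carboxylate, via resorcinol 15 (not isolated)
Conditions: CsF (1.5 equiv), DMF, rt; then K2CO3 (3 equiv), BnBr (2.4 equiv), 50 °C
Reagents that add atoms: benzyl bromide, BrCc1ccccc1
Why: Fluoride cleaves the aryl silyl ether and both phenoxides of 15 are benzylated (Williamson ether synthesis), which makes the two oxygens flanking the piperidine identical and the two free ring positions equivalent for the later ring closure.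

**Step 7**
Reactants: 16 tert-butyl (R)-2-[2,6-bis(benzyloxy)-4-(prop-2-en-1-yloxy)phenyl]piperidine-1-carboxylate
Product: 17 (R)-2-[2,6-bis(benzyloxy)-4-(prop-2-en-1-yloxy)phenyl]-1-methylpiperidine
Conditions: LiAlH4 (4 equiv), THF, 65 °C
Reagents that add atoms: none
Why: LiAlH4 reduces the tert-butyl carbamate through the formamide to the N-methyl amine (carbamate-to-methyl reduction), the Boc carbonyl carbon becoming the N-methyl group, while aryl benzyl and allyl ethers are inert to hydride.

**Step 8**
Reactants: 17 (R)-2-[2,6-bis(benzyloxy)-4-(prop-2-en-1-yloxy)phenyl]-1-methylpiperidine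
Product: 18 3,5-bis(benzyloxy)-4-[(R)-1-methylpiperidin-2-yl]phenol
Conditions: Pd(PPh3)4 (5 mol %), morpholine (5 equiv), THF, rt
Reagents that add atoms: none
Why: Tsuji–Trost deallylation, in which zerovalent palladium ionizes the aryl allyl ether to a π-allyl complex and the phenoxide and morpholine captures the allyl group, leaving benzyl ethers and the tertiary amine untouched.

**Step 9**
Reactants: 19 4-(benzyloxy)benzaldehyde
Product: 20 (R)-1-[4-(benzyloxy)phenyl]but-3-en-1-ol
Conditions: (+)-Ipc2BOMe [(−)-α-pinene series] (1.3 equiv), CH2=CHCH2MgBr (1.2 equiv), Et2O, 0 °C → rt; then 19, −78 °C; NaOH, H2O2, 0 °C → rt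
Reagents that add atoms: allylmagnesium bromide, C=CC[Mg]Br
Why: Brown asymmetric allylboration through a chair Zimmerman–Traxler transition state, in which the B-allyl reagent of the (−)-α-pinene series is expected to deliver allyl to the Re face of the aryl aldehyde and so set the R carbinol.

**Step 10**
Reactants: 18 3,5-bis(benzyloxy)-4-[(R)-1-methylpiperidin-2-yl]phenol; 20 (R)-1-[4-(benzyloxy)phenyl]but-3-en-1-ol
Product: 21 (R)-2-{2,6-bis(benzyloxy)-4-[(S)-1-(4-(benzyloxy)phenyl)but-3-en-1-yloxy]phenyl}-1-methylpiperidine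
Conditions: PPh3 (1.5 equiv), DIAD (1.5 equiv), toluene, 0 °C → rt
Reagents that add atoms: none
Why: Mitsunobu etherification, in which the phenoxide of 18 displaces the alkoxyphosphonium ion of 20 by SN2 with inversion and turns the R carbinol into the S aryl ether (future C2); the non-polar solvent and low temperature are chosen to disfavour ionization of the p-benzyloxybenzylic centre.

**Step 11**
Reactants: 21 (R)-2-{2,6-bis(benzyloxy)-4-[(S)-1-(4-(benzyloxy)phenyl)but-3-en-1-yloxy]phenyl}-1-methylpiperidine
Product: 22 (S)-3-[4-(benzyloxy)phenyl]-3-{3,5-bis(benzyloxy)-4-[(R)-1-methylpiperidin-2-yl]phenoxy}propanal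
Conditions: OsO4 (2 mol %), NaIO4 (4 equiv), 2,6-lutidine (2 equiv), 1,4-dioxane–H2O (3:1), rt; used crude
Reagents that add atoms: osmium tetroxide, O=[Os](=O)(=O)=O; sodium periodate, [Na+].[O-]I(=O)(=O)=O
Why: Lemieux–Johnson oxidation, in which OsO4 dihydroxylates only the terminal alkene and periodate cleaves the diol to the aldehyde, sparing the electron-rich trialkoxyarene that ozone would attack.

**Step 12**
Reactants: 22 (S)-3-[4-(benzyloxy)phenyl]-3-{3,5-bis(benzyloxy)-4-[(R)-1-methylpiperidin-2-yl]phenoxy}propanal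
Product: 23 (S)-3-[4-(benzyloxy)phenyl]-3-{3,5-bis(benzyloxy)-4-[(R)-1-methylpiperidin-2-yl]phenoxy}propanoic acid
Conditions: NaClO2 (3 equiv), NaH2PO4 (3 equiv), 2-methylbut-2-ene (20 equiv), t-BuOH–H2O, 0 °C → rt
Reagents that add atoms: sodium chlorite, [Na+].[O-]Cl=O
Why: Pinnick oxidation by chlorous acid at about pH 4, where the amine is protonated and β-elimination of the phenol is not promoted, with 2-methylbut-2-ene scavenging HOCl before it can chlorinate ring A.

**Step 13**
Reactants: 23 (S)-3-[4-(benzyloxy)phenyl]-3-{3,5-bis(benzyloxy)-4-[(R)-1-methylpiperidin-2-yl]phenoxy}propanoic acid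
Product: 25 (S)-5,7-bis(benzyloxy)-2-[4-(benzyloxy)phenyl]-6-[(R)-1-methylpiperidin-2-yl]chroman-4-one, via mixed anhydride 24 (not isolated)
Conditions: (CF3CO)2O (2.5 equiv), CH2Cl2, 0 °C → rt; aqueous NaHCO3 work-up
Reagents that add atoms: none
Why: Intramolecular Friedel–Crafts acylation via mixed anhydride 24, in which the acyl group attacks one of the two equivalent ring positions ortho to the ether oxygen (each activated by three alkoxy groups) and closes the six-membered ring C, while the protonated amine is inert and C2 is not involved.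

**Step 14**
Reactants: 25 (S)-5,7-bis(benzyloxy)-2-[4-(benzyloxy)phenyl]-6-[(R)-1-methylpiperidin-2-yl]chroman-4-one
Product: 26 (2S)-5,7-dihydroxy-2-(4-hydroxyphenyl)-6-[(2R)-1-methylpiperidin-2-yl]-2,3-dihydro-4H-chromen-4-one
Conditions: H2 (1 atm), Pd/C (10% Pd), EtOAc–MeOH, CH3CO2H (2 equiv), rt; stopped after uptake of 3 equiv H2; free base after neutralisation
Reagents that add atoms: none
Why: Hydrogenolysis of the three aryl benzyl ethers on palladium, with acetic acid keeping the amine protonated so that it does not poison the catalyst, while the benzylic C2–O1 and C2'–N bonds, which lie in rings at hindered secondary centres, should react much more slowly.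

**Compound list**
1 | tert-butyl (R)-2-(hydroxymethyl)piperidine-1-carboxylate | CC(C)(C)OC(=O)N1CCCC[C@@H]1CO | starting material
2 | tert-butyl (R)-2-formylpiperidine-1-carboxylate | CC(C)(C)OC(=O)N1CCCC[C@@H]1C=O | intermediate
3 | tert-butyl (R)-2-ethynylpiperidine-1-carboxylate | CC(C)(C)OC(=O)N1CCCC[C@@H]1C#C | intermediate
4 | lithium acetylide of 3 | CC(C)(C)OC(=O)N1CCCC[C@@H]1C#C[Li] | intermediate
5 | lithium ynolate, lithium 2-[(R)-1-(tert-butoxycarbonyl)piperidin-2-yl]ethynolate | CC(C)(C)OC(=O)N1CCCC[C@@H]1C#CO[Li] | intermediate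
6 | tert-butyl (R)-2-[(triisopropylsilyloxy)ethynyl]piperidine-1-carboxylate | CC(C)(C)OC(=O)N1CCCC[C@@H]1C#CO[Si](C(C)C)(C(C)C)C(C)C | intermediate
7 | 3-ethoxycyclobut-2-en-1-one | CCOC1=CC(=O)C1 | starting material
8 | prop-2-en-1-ol (allyl alcohol) | C=CCO | starting material
9 | 3-(prop-2-en-1-yloxy)cyclobut-2-en-1-one | C=CCOC1=CC(=O)C1 | intermediate
10 | vinylketene, 3-(prop-2-en-1-yloxy)buta-1,3-dien-1-one | C=CCOC(=C)C=C=O | intermediate
11 | tert-butyl (2R)-2-{4-oxo-3-[1-(prop-2-en-1-yloxy)ethenyl]-2-(triisopropylsilyloxy)cyclobut-1-en-1-yl}piperidine-1-carboxylate (both epimers at the ring CH) | CC(C)(C)OC(=O)N1CCCC[C@@H]1C1=C(O[Si](C(C)C)(C(C)C)C(C)C)C(C(=C)OCC=C)C1=O | intermediate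
12 | dienylketene, ketene carbon and alkoxyvinyl group cis on the central C=C | CC(C)(C)OC(=O)N1CCCC[C@@H]1C(=C=O)/C(O[Si](C(C)C)(C(C)C)C(C)C)=C\C(=C)OCC=C | intermediate
13 | tert-butyl (R)-2-[6-oxo-4-(prop-2-en-1-yloxy)-2-(triisopropylsilyloxy)cyclohexa-1,3-dien-1-yl]piperidine-1-carboxylate | CC(C)(C)OC(=O)N1CCCC[C@@H]1C1=C(O[Si](C(C)C)(C(C)C)C(C)C)C=C(OCC=C)CC1=O | intermediate
14 | tert-butyl (R)-2-[2-hydroxy-4-(prop-2-en-1-yloxy)-6-(triisopropylsilyloxy)phenyl]piperidine-1-carboxylate | CC(C)(C)OC(=O)N1CCCC[C@@H]1c1c(O)cc(OCC=C)cc1O[Si](C(C)C)(C(C)C)C(C)C | intermediate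
15 | tert-butyl (R)-2-[2,6-dihydroxy-4-(prop-2-en-1-yloxy)phenyl]piperidine-1-carboxylate (present as its phenoxide) | CC(C)(C)OC(=O)N1CCCC[C@@H]1c1c(O)cc(OCC=C)cc1O | intermediate
16 | tert-butyl (R)-2-[2,6-bis(benzyloxy)-4-(prop-2-en-1-yloxy)phenyl]piperidine-1-carboxylate | CC(C)(C)OC(=O)N1CCCC[C@@H]1c1c(OCc2ccccc2)cc(OCC=C)cc1OCc1ccccc1 | intermediate
17 | (R)-2-[2,6-bis(benzyloxy)-4-(prop-2-en-1-yloxy)phenyl]-1-methylpiperidine | CN1CCCC[C@@H]1c1c(OCc2ccccc2)cc(OCC=C)cc1OCc1ccccc1 | intermediate
18 | 3,5-bis(benzyloxy)-4-[(R)-1-methylpiperidin-2-yl]phenol | CN1CCCC[C@@H]1c1c(OCc2ccccc2)cc(O)cc1OCc1ccccc1 | intermediate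
19 | 4-(benzyloxy)benzaldehyde | O=Cc1ccc(OCc2ccccc2)cc1 | starting material
20 | (R)-1-[4-(benzyloxy)phenyl]but-3-en-1-ol | C=CC[C@@H](O)c1ccc(OCc2ccccc2)cc1 | intermediate
21 | (R)-2-{2,6-bis(benzyloxy)-4-[(S)-1-(4-(benzyloxy)phenyl)but-3-en-1-yloxy]phenyl}-1-methylpiperidine | C=CC[C@H](Oc1cc(OCc2ccccc2)c([C@H]2CCCCN2C)c(OCc2ccccc2)c1)c1ccc(OCc2ccccc2)cc1 | intermediate
22 | (S)-3-[4-(benzyloxy)phenyl]-3-{3,5-bis(benzyloxy)-4-[(R)-1-methylpiperidin-2-yl]phenoxy}propanal | O=CC[C@H](Oc1cc(OCc2ccccc2)c([C@H]2CCCCN2C)c(OCc2ccccc2)c1)c1ccc(OCc2ccccc2)cc1 | intermediate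
23 | (S)-3-[4-(benzyloxy)phenyl]-3-{3,5-bis(benzyloxy)-4-[(R)-1-methylpiperidin-2-yl]phenoxy}propanoic acid | OC(=O)C[C@H](Oc1cc(OCc2ccccc2)c([C@H]2CCCCN2C)c(OCc2ccccc2)c1)c1ccc(OCc2ccccc2)cc1 | intermediate
24 | mixed anhydride of 23 with trifluoroacetic acid (amine protonated in the flask) | O=C(C[C@H](Oc1cc(OCc2ccccc2)c([C@H]2CCCCN2C)c(OCc2ccccc2)c1)c1ccc(OCc2ccccc2)cc1)OC(=O)C(F)(F)F | intermediate
25 | (S)-5,7-bis(benzyloxy)-2-[4-(benzyloxy)phenyl]-6-[(R)-1-methylpiperidin-2-yl]chroman-4-one | CN1CCCC[C@@H]1c1c(OCc2ccccc2)cc2c(c1OCc1ccccc1)C(=O)C[C@@H](c1ccc(OCc3ccccc3)cc1)O2 | intermediate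
26 | (2S)-5,7-dihydroxy-2-(4-hydroxyphenyl)-6-[(2R)-1-methylpiperidin-2-yl]-2,3-dihydro-4H-chromen-4-one | CN1CCCC[C@@H]1c1c(O)cc2c(c1O)C(=O)C[C@@H](c1ccc(O)cc1)O2 | target

**Step count**
Total: 14 steps. Longest linear sequence: 12 steps (1, 2, 3, 5, 6, 7, 8, 10, 11, 12, 13, 14 from compound 1). Steps 4 and 9 are side branches.

**Steps most likely to fail**

Step 5. The trapping of vinylketene 10 may fail: at the temperature needed to open the strained alkoxycyclobutenone, the ketene may be lost to self-condensation or to O-acylation of the phenol already formed before it meets the α-branched alkyne. The fallback makes 10 cold and in the presence of the alkyne by 1,4-dehydrochlorination instead of ring opening. It sets out from allyl alcohol 8 and siloxyalkyne 6 and returns at alkenylcyclobutenone 11, hence 14. The sodium alkoxide of 8 (NaH, THF) displaces chloride from (E)-3-chlorobut-2-enoic acid by addition–elimination to give (E)-3-(prop-2-en-1-yloxy)but-2-enoic acid F1. Oxalyl chloride converts it into (E)-3-(prop-2-en-1-yloxy)but-2-enoyl chloride F2. Et3N is then added slowly to F2 and 6 in toluene at 0 °C, so that γ-deprotonation gives 10, which should undergo the [2+2] addition to 11 at or below room temperature. Warming to 80 °C completes the electrocyclic steps to 14.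

Step 10. Partial ionization of the alkoxyphosphonium ion at the p-benzyloxybenzylic carbon would erode stereochemical fidelity at the future C2 and give elimination to the arylbutadiene. The fallback builds ring C first and sets C2 by catalyst control. It sets out from phenol 18 and returns at flavanone 25. The sodium phenoxide of 18 (NaH, DMF) opens oxetan-2-one at the alkyl C–O bond to give 3-{3,5-bis(benzyloxy)-4-[(R)-1-methylpiperidin-2-yl]phenoxy}propanoic acid F3. (CF3CO)2O closes it by Friedel–Crafts acylation to 5,7-bis(benzyloxy)-6-[(R)-1-methylpiperidin-2-yl]chroman-4-one F4; no acid-labile benzylic ether is present at this stage. Dehydrogenation with 2-iodoxybenzoic acid in DMSO on the trifluoroacetate salt gives 5,7-bis(benzyloxy)-6-[(R)-1-methylpiperidin-2-yl]-4H-chromen-4-one F5. A Hayashi–Miyaura asymmetric 1,4-addition of 4-(benzyloxy)phenylboronic acid with [Rh(OH)(cod)]2 and a chiral bisphosphine then gives 25. The ligand enantiomer that leads to 2S would have to be fixed in a trial run.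

Step 13. Under the acidic acylation conditions, ionization of the open-chain benzylic aryl ether or β-elimination of the phenoxide from the activated acyl species may compete with ring closure. The fallback is an anionic closure that uses no acid. It sets out from acid 23 and returns at 25. Compound 23, as its trifluoroacetate salt, is monobrominated with N-bromosuccinimide at one of the two equivalent positions ortho to the ether oxygen to give (S)-3-[4-(benzyloxy)phenyl]-3-{3,5-bis(benzyloxy)-2-bromo-4-[(R)-1-methylpiperidin-2-yl]phenoxy}propanoic acid F6. t-BuLi in THF at −78 °C forms the lithium carboxylate and, by bromine–lithium exchange, the aryllithium, which adds to the carboxylate (Parham cyclization). Aqueous work-up of the dilithium gem-diolate gives 25.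

**Further compounds**
F1 | step 5 | (E)-3-(prop-2-en-1-yloxy)but-2-enoic acid | C=CCO/C(C)=C/C(=O)O
F2 | step 5 | (E)-3-(prop-2-en-1-yloxy)but-2-enoyl chloride | C=CCO/C(C)=C/C(Cl)=O
F3 | step 10 | 3-{3,5-bis(benzyloxy)-4-[(R)-1-methylpiperidin-2-yl]phenoxy}propanoic acid | CN1CCCC[C@@H]1c1c(OCc2ccccc2)cc(OCCC(=O)O)cc1OCc1ccccc1
F4 | step 10 | 5,7-bis(benzyloxy)-6-[(R)-1-methylpiperidin-2-yl]chroman-4-one | CN1CCCC[C@@H]1c1c(OCc2ccccc2)cc2OCCC(=O)c2c1OCc1ccccc1
F5 | step 10 | 5,7-bis(benzyloxy)-6-[(R)-1-methylpiperidin-2-yl]-4H-chromen-4-one | CN1CCCC[C@@H]1c1c(OCc2ccccc2)cc2occc(=O)c2c1OCc1ccccc1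
F6 | step 13 | (S)-3-[4-(benzyloxy)phenyl]-3-{3,5-bis(benzyloxy)-2-bromo-4-[(R)-1-methylpiperidin-2-yl]phenoxy}propanoic acid | OC(=O)C[C@H](Oc1cc(OCc2ccccc2)c([C@H]2CCCCN2C)c(OCc2ccccc2)c1Br)c1ccc(OCc2ccccc2)cc1
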